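**Retrosynthetic overview**

1. The ten-membered carbocycle (C1–C10) is closed last, across C7–C8, by an intramolecular Nozaki–Hiyama–Kishi allylation of the C8 aldehyde with the 3-(bromomethyl)butenolide 31 (C13–Br, C11=C7). The enabling feature is the homoallylic array O8–C8–C7–C11=C13 on the fusion atom C7 shared by the lactone and the carbocycle, which is the retron of an allyl-metal/aldehyde addition with allyl transposition.
2. Before that, the epoxide (Shi epoxidation of the (E)-C1=C10 bond) and the lactone are already in place. The butenolide O6–C12 comes from a C6 propargylic alcohol by Red-Al/I2 and Pd/CO carbonylation, and C6 from Noyori reduction of an ynone.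
3. The (Z)-C4=C5 bond comes from a temporary butenolide (Bestmann ylide on the C3-hydroxy C4-ketone), which is opened again as a Weinreb amide.
4. C3 and the C15–C4–C3 unit come from an SAMP-hydrazone alkylation of 2,2-dimethyl-1,3-dioxan-5-one with an (E)-allylic bromide made by Negishi carboalumination of but-3-yn-1-ol.
5. Ring order: temporary butenolide (opened again) → lactone → epoxide → ten-membered ring. Endgame: Mitsunobu angeloylation with inversion at C8, then desilylation.

Key step: step 20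

Remark: atom labels follow germacranolide numbering (C1–C10 carbocycle; C11, C12, C13 = α-carbon, carbonyl and exo-methylene of the lactone; C14 = methyl on C10; C15 = CH2OH on C4); in this numbering the target is (1R,3S,4Z,6R,7R,8R,10R) and its ester is the angelate [(Z)-2-methylbut-2-enoate].

**Route**

Step 1
Reactants: 1 but-3-yn-1-ol
Product: 2 1-[(but-3-yn-1-yloxy)methyl]-4-methoxybenzene
Conditions: NaH, PMBCl, Bu4NI (cat.), THF/DMF, 0 °C → rt
Reagents that add atoms: 4-methoxybenzyl chloride COc1ccc(CCl)cc1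
Why: Williamson etherification puts a PMB group on the future C8 oxygen, which can later be removed oxidatively (DDQ) in the presence of the allylic bromide and the epoxide; no stereocentre is formed.

Step 2
Reactants: 2 1-[(but-3-yn-1-yloxy)methyl]-4-methoxybenzene
Product: 4 (2E)-5-[(4-methoxybenzyl)oxy]-3-methylpent-2-en-1-ol, via alkenyldimethylalane 3 (not isolated)
Conditions: Me3Al, Cp2ZrCl2 (cat.), CH2Cl2, 0 °C → rt; then n-BuLi, THF, −78 °C; (CH2O)n, rt; cold 1 M HCl work-up
Reagents that add atoms: trimethylaluminium C[Al](C)C; formaldehyde (as paraformaldehyde) C=O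
Why: Negishi Zr-catalysed carboalumination adds methyl (C14) and Al syn across the alkyne with Al on the terminal carbon, which fixes the (E)-C1=C10 geometry, and the ate complex is hydroxymethylated with retention to add C2.

Step 3
Reactants: 4 (2E)-5-[(4-methoxybenzyl)oxy]-3-methylpent-2-en-1-ol
Product: 5 1-({[(3E)-5-bromo-3-methylpent-3-en-1-yl]oxy}methyl)-4-methoxybenzene
Conditions: CBr4, PPh3, CH2Cl2, 0 °C
Reagents that add atoms: tetrabromomethane BrC(Br)(Br)Br
Why: Appel bromination replaces the primary allylic hydroxyl by SN2 at the CH2 carbon without allylic transposition or loss of the (E)-geometry.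

Step 4
Reactants: 6 2,2-dimethyl-1,3-dioxan-5-one + 7 (2S)-2-(methoxymethyl)pyrrolidin-1-amine (SAMP)
Product: 8 (2S)-N-(2,2-dimethyl-1,3-dioxan-5-ylidene)-2-(methoxymethyl)pyrrolidin-1-amine
Conditions: benzene, reflux, Dean–Stark
Reagents that add atoms: none
Why: Hydrazone condensation with azeotropic removal of water installs the chiral auxiliary on the dihydroxyacetone equivalent.

Step 5
Reactants: 8 SAMP hydrazone of 2,2-dimethyl-1,3-dioxan-5-one + 5 (E)-allylic bromide
Product: 10 (2S)-N-[(4S)-4-{(2E)-5-[(4-methoxybenzyl)oxy]-3-methylpent-2-en-1-yl}-2,2-dimethyl-1,3-dioxan-5-ylidene]-2-(methoxymethyl)pyrrolidin-1-amine, via lithium azaenolate 9 (not isolated)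
Conditions: t-BuLi, THF, −78 °C; then 5, −100 → −78 °C
Reagents that add atoms: none
Why: Enders SAMP-hydrazone α-alkylation: the lithium azaenolate, chelated by the methoxymethyl arm, is alkylated by the allylic bromide (SN2) on the face away from the pyrrolidine, which sets C3 as S and forms the C2–C3 bond.

Step 6
Reactants: 10 alkylated SAMP hydrazone
Product: 12 (3S,5E)-1,3-dihydroxy-8-[(4-methoxybenzyl)oxy]-6-methyloct-5-en-2-one, via dioxanone 11 (not isolated)
Conditions: sat. aq. oxalic acid, Et2O, rt; then 1 M aq. HCl, THF, rt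
Reagents that add atoms: water O
Why: Mild acid hydrolysis cleaves first the hydrazone (auxiliary recoverable) and then the isopropylidene acetal, conditions under which the α-oxygenated centre C3 should not enolise and the PMB ether should survive.

Step 7
Reactants: 12 (3S,5E)-1,3-dihydroxy-8-[(4-methoxybenzyl)oxy]-6-methyloct-5-en-2-one
Product: 13 (3S,5E)-1-[(tert-butyldimethylsilyl)oxy]-3-hydroxy-8-[(4-methoxybenzyl)oxy]-6-methyloct-5-en-2-one
Conditions: TBSCl (1.05 equiv), imidazole, CH2Cl2, −20 → 0 °C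
Reagents that add atoms: tert-butyldimethylsilyl chloride CC(C)(C)[Si](C)(C)Cl
Why: Silylation with one equivalent of TBSCl is selective for the primary C15 hydroxyl over the secondary C3 hydroxyl and leaves the α-hydroxy ketone required for the next step.

Step 8
Reactants: 13 C15-silylated α-hydroxy ketone + 14 (triphenylphosphoranylidene)ketene (Bestmann ylide)
Product: 16 (5S)-4-{[(tert-butyldimethylsilyl)oxy]methyl}-5-{(2E)-5-[(4-methoxybenzyl)oxy]-3-methylpent-2-en-1-yl}furan-2(5H)-one, via acyl ylide 15 (not isolated)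
Conditions: toluene, 90 °C
Reagents that add atoms: none
Why: Bestmann ylide addition–intramolecular Wittig reaction: the C3 hydroxyl adds to the ketene and the resulting ester ylide olefinates the neighbouring C4 ketone, so the temporary butenolide ring forces C3 and C6 cis on the new C4=C5 bond, which is the Z geometry of the target.

Step 9
Reactants: 16 temporary butenolide
Product: 17 (2Z,4S,6E)-3-{[(tert-butyldimethylsilyl)oxy]methyl}-4-hydroxy-N-methoxy-9-[(4-methoxybenzyl)oxy]-N,7-dimethylnona-2,6-dienamide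
Conditions: MeNH(OMe)·HCl, Me3Al, CH2Cl2, 0 °C → rt; Rochelle salt work-up; crude used at once
Reagents that add atoms: N,O-dimethylhydroxylamine hydrochloride CNOC.Cl
Why: Weinreb aminolysis with the aluminium amide opens the lactone by 1,2-acyl substitution to the (Z)-γ-hydroxy enamide without changing the alkene geometry.

Step 10
Reactants: 17 (Z)-γ-hydroxy Weinreb amide
Product: 18 (2Z,4S,6E)-4-[(tert-butyldimethylsilyl)oxy]-3-{[(tert-butyldimethylsilyl)oxy]methyl}-N-methoxy-9-[(4-methoxybenzyl)oxy]-N,7-dimethylnona-2,6-dienamide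
Conditions: TBSOTf, 2,6-lutidine, CH2Cl2, −78 °C
Reagents that add atoms: tert-butyldimethylsilyl trifluoromethanesulfonate CC(C)(C)[Si](C)(C)OS(=O)(=O)C(F)(F)F
Why: Fast low-temperature silylation caps the C3 hydroxyl and so blocks relactonisation.

Step 11
Reactants: 19 prop-2-yn-1-ol
Product: 20 triethyl(prop-2-yn-1-yloxy)silane
Conditions: TESCl, imidazole, CH2Cl2, 0 °C
Reagents that add atoms: chlorotriethylsilane CC[Si](Cl)(CC)CC
Why: Standard silylation gives a propargylic ether whose TES group can later be removed in the presence of the TBS and PMB ethers.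

Step 12
Reactants: 18 bis-silylated Weinreb amide + 20 triethyl(prop-2-yn-1-yloxy)silane
Product: 22 (5Z,7S,9E)-7-[(tert-butyldimethylsilyl)oxy]-6-{[(tert-butyldimethylsilyl)oxy]methyl}-12-[(4-methoxybenzyl)oxy]-10-methyl-1-[(triethylsilyl)oxy]dodeca-5,9-dien-2-yn-4-one, via lithium acetylide 21 (not isolated)
Conditions: 20, n-BuLi, THF, −78 °C; then 18, −78 → −40 °C; AcOH quench at −78 °C
Reagents that add atoms: none
Why: The lithium acetylide adds once to the Weinreb amide (chelated tetrahedral intermediate) to form the C6–C7 bond, and the cold acidic quench prevents conjugate addition of the released hydroxylamine to the ynone.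

Step 13
Reactants: 22 cross-conjugated ynone
Product: 23 (4R,5Z,7S,9E)-7-[(tert-butyldimethylsilyl)oxy]-6-{[(tert-butyldimethylsilyl)oxy]methyl}-12-[(4-methoxybenzyl)oxy]-10-methyl-1-[(triethylsilyl)oxy]dodeca-5,9-dien-2-yn-4-ol
Conditions: Ru[(R,R)-TsDPEN](p-cymene) (3 mol%), i-PrOH, rt
Reagents that add atoms: none
Why: Noyori asymmetric transfer hydrogenation of the alkynyl ketone, in which the alkyne is the π-directing group in the six-membered Ru–H/N–H transition state, so the (R,R)-catalyst should give the 6R carbinol under reagent control.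

Step 14
Reactants: 23 (R)-propargylic alcohol
Product: 25 (2Z,4R,5Z,7S,9E)-7-[(tert-butyldimethylsilyl)oxy]-6-{[(tert-butyldimethylsilyl)oxy]methyl}-2-iodo-12-[(4-methoxybenzyl)oxy]-10-methyl-1-[(triethylsilyl)oxy]dodeca-2,5,9-trien-4-ol, via vinylalanate 24 (not isolated)
Conditions: Red-Al, THF, 0 °C → rt; EtOAc; then I2, −78 → 0 °C
Reagents that add atoms: iodine II
Why: Hydroxyl-directed trans-hydroalumination of the propargylic alcohol delivers H to C7 and Al to C11 through a five-membered alanate, which iodine cleaves with retention to give the (Z)-γ-hydroxy vinyl iodide.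

Step 15
Reactants: 25 (Z)-γ-hydroxy vinyl iodide
Product: 27 (5R)-5-{(1Z,3S,5E)-3-[(tert-butyldimethylsilyl)oxy]-2-{[(tert-butyldimethylsilyl)oxy]methyl}-8-[(4-methoxybenzyl)oxy]-6-methylocta-1,5-dien-1-yl}-3-(hydroxymethyl)furan-2(5H)-one, via TES-protected butenolide 26 (not isolated)
Conditions: PdCl2(PPh3)2 (5 mol%), CO (1 atm), K2CO3, THF, 45 °C; filter; then PPTS, MeOH, 0 °C
Reagents that add atoms: carbon monoxide [C-]#[O+]
Why: Pd-catalysed carbonylative lactonisation (oxidative addition into C11–I, CO insertion, capture of the acyl-Pd by the cis C6 hydroxyl) closes the lactone with retention at C6, and mild acid methanolysis then removes only the TES ether.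

Step 16
Reactants: 27 3-(hydroxymethyl)butenolide
Product: 28 (5R)-5-{(1Z,3S)-3-[(tert-butyldimethylsilyl)oxy]-2-{[(tert-butyldimethylsilyl)oxy]methyl}-4-[(2R,3R)-3-{2-[(4-methoxybenzyl)oxy]ethyl}-3-methyloxiran-2-yl]but-1-en-1-yl}-3-(hydroxymethyl)furan-2(5H)-one
Conditions: D-fructose-derived Shi ketone, Oxone, K2CO3, Bu4NHSO4, borate/EDTA buffer (pH ≈ 9), MeCN–DMM–H2O, −5 °C
Reagents that add atoms: potassium peroxymonosulfate (Oxone) [K+].[O-]S(=O)(=O)OO
Why: Shi asymmetric epoxidation: the chiral dioxirane attacks the electron-rich (E)-trisubstituted C1=C10 bond through a spiro transition state to give the (1R,10R)-epoxide, while the C4=C5 bond (three allylic C–O bonds) and the butenolide are electron-poor and should not react.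

Step 17
Reactants: 28 epoxy 3-(hydroxymethyl)butenolide
Product: 29 (5R)-3-(bromomethyl)-5-{(1Z,3S)-3-[(tert-butyldimethylsilyl)oxy]-2-{[(tert-butyldimethylsilyl)oxy]methyl}-4-[(2R,3R)-3-{2-[(4-methoxybenzyl)oxy]ethyl}-3-methyloxiran-2-yl]but-1-en-1-yl}furan-2(5H)-one
Conditions: CBr4, PPh3, CH2Cl2, −20 → 0 °C
Reagents that add atoms: tetrabromomethane BrC(Br)(Br)Br
Why: Appel bromination of the primary allylic alcohol under neutral conditions should leave the trisubstituted epoxide and the base-sensitive butenolide untouched.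

Step 18
Reactants: 29 3-(bromomethyl)butenolide PMB ether
Product: 30 (5R)-3-(bromomethyl)-5-{(1Z,3S)-3-[(tert-butyldimethylsilyl)oxy]-2-{[(tert-butyldimethylsilyl)oxy]methyl}-4-[(2R,3R)-3-(2-hydroxyethyl)-3-methyloxiran-2-yl]but-1-en-1-yl}furan-2(5H)-one
Conditions: DDQ, CH2Cl2/pH 7 buffer, 0 °C
Reagents that add atoms: none
Why: Oxidative PMB cleavage with DDQ is neutral and should leave the allylic bromide, the epoxide and the silyl ethers intact.

Step 19
Reactants: 30 bromo alcohol
Product: 31 2-[(2R,3R)-3-{(2S,3Z)-4-[(2R)-4-(bromomethyl)-5-oxo-2,5-dihydrofuran-2-yl]-2-[(tert-butyldimethylsilyl)oxy]-3-{[(tert-butyldimethylsilyl)oxy]methyl}but-3-en-1-yl}-2-methyloxiran-2-yl]acetaldehyde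
Conditions: Dess–Martin periodinane, NaHCO3, CH2Cl2, 0 °C; used crude
Reagents that add atoms: none
Why: Buffered Dess–Martin oxidation gives the β,γ-epoxy aldehyde without base, so epoxide opening by α-deprotonation is avoided if the aldehyde is used at once.

Step 20
Reactants: 31 bromo aldehyde
Product: 33 (1R,3S,4Z,6R,7R,8S,10R)-3,15-bis[(tert-butyldimethylsilyl)oxy]-1,10-epoxy-8-hydroxygermacra-4,11(13)-dien-12,6-olide, via allylchromium(III) species 32 (not isolated)
Conditions: CrCl2 (10 equiv), THF (degassed), rt, syringe-pump addition of 31 over 12 h (final 2 mM)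
Reagents that add atoms: none
Why: Two equivalents of Cr(II) reduce the allylic C13–Br bond to a σ-allylchromium(III) that adds through its γ-carbon C7 (the butenolide β-carbon) to the Cr-bound C8 aldehyde in a six-membered chair (Zimmerman–Traxler) transition state, and the allyl transposition unveils the C11=C13 exo-methylene. The closest known reaction types are the Nozaki–Hiyama (Barbier) allylation of aldehydes with 3-(bromomethyl)furan-2(5H)-ones, which gives β-(hydroxyalkyl)-α-methylene-γ-butyrolactones, and Cr(II)-mediated intramolecular allylations that close ten-membered germacranolide rings. The carbocycle is closed by C7–C8 bond formation in a ten-membered mode that is exo with respect to the aldehyde C=O and SE2′ (endo) with respect to the butenolide C7=C11 bond. C7 (R) is controlled by the C6 stereocentre: the aldehyde arm, anchored at C5, should reach C7 without eclipsing the C6–C5 bond only from the face opposite to C5, which gives the trans-fused lactone. C8 is controlled by the chair: the ring locks the allyl unit in the E-type geometry (C6 trans to C13) and the tether carbon C9 must point away from the lactone, so the anti (8S) carbinol is expected, which step 21 inverts. The step needs γ- over α-attack (secured by the primary C13–Cr bond and the cyclic transition state), intra- over intermolecular coupling (high dilution and slow addition) and tolerance of the epoxide and silyl ethers (Cr(II) should be inert to both).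

Step 21
Reactants: 33 macrocyclic 8S alcohol + 34 angelic acid [(2Z)-2-methylbut-2-enoic acid]
Product: 35 (1R,3S,4Z,6R,7R,8R,10R)-8-angeloyloxy-3,15-bis[(tert-butyldimethylsilyl)oxy]-1,10-epoxygermacra-4,11(13)-dien-12,6-olide
Conditions: PPh3, DIAD, toluene, 0 °C → rt
Reagents that add atoms: none
Why: Mitsunobu esterification: the angelate displaces the C8 alkoxyphosphonium by SN2, which inverts C8 from S to the required R and installs the ester in the same operation.

Step 22
Reactants: 35 bis-TBS-protected angelate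
Product: 36 (1R,3S,4Z,6R,7R,8R,10R)-8-angeloyloxy-1,10-epoxy-3,15-dihydroxygermacra-4,11(13)-dien-12,6-olide (CNP0187917.1)
Conditions: HF·pyridine, pyridine, THF, 0 °C → rt
Reagents that add atoms: none
Why: Pyridine-buffered fluoride desilylation removes both TBS ethers under conditions that should spare the epoxide, the α-methylene lactone and the angelate; no stereocentre is touched.

**Compound list**

1 | but-3-yn-1-ol | C#CCCO | starting material
2 | 1-[(but-3-yn-1-yloxy)methyl]-4-methoxybenzene | C#CCCOCc1ccc(OC)cc1 | intermediate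
3 | dimethyl{(1E)-4-[(4-methoxybenzyl)oxy]-2-methylbut-1-en-1-yl}alane | C[Al](C)/C=C(C)/CCOCc1ccc(OC)cc1 | intermediate
4 | (2E)-5-[(4-methoxybenzyl)oxy]-3-methylpent-2-en-1-ol | OC/C=C(C)/CCOCc1ccc(OC)cc1 | intermediate
5 | 1-({[(3E)-5-bromo-3-methylpent-3-en-1-yl]oxy}methyl)-4-methoxybenzene | BrC/C=C(C)/CCOCc1ccc(OC)cc1 | intermediate
6 | 2,2-dimethyl-1,3-dioxan-5-one | CC1(C)OCC(=O)CO1 | starting material
7 | (2S)-2-(methoxymethyl)pyrrolidin-1-amine (SAMP) | COC[C@@H]1CCCN1N | starting material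
8 | (2S)-N-(2,2-dimethyl-1,3-dioxan-5-ylidene)-2-(methoxymethyl)pyrrolidin-1-amine | COC[C@@H]1CCCN1N=C1COC(C)(C)OC1 | intermediate
9 | lithium azaenolate of 8 | COC[C@@H]1CCCN1[N-]C1=COC(C)(C)OC1.[Li+] | intermediate
10 | (2S)-N-[(4S)-4-{(2E)-5-[(4-methoxybenzyl)oxy]-3-methylpent-2-en-1-yl}-2,2-dimethyl-1,3-dioxan-5-ylidene]-2-(methoxymethyl)pyrrolidin-1-amine (C=N geometry left open) | COC[C@@H]1CCCN1N=C1COC(C)(C)O[C@H]1C/C=C(C)/CCOCc1ccc(OC)cc1 | intermediate
11 | (4S)-4-{(2E)-5-[(4-methoxybenzyl)oxy]-3-methylpent-2-en-1-yl}-2,2-dimethyl-1,3-dioxan-5-one | CC1(C)OCC(=O)[C@H](C/C=C(C)/CCOCc2ccc(OC)cc2)O1 | intermediate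
12 | (3S,5E)-1,3-dihydroxy-8-[(4-methoxybenzyl)oxy]-6-methyloct-5-en-2-one | OCC(=O)[C@@H](O)C/C=C(C)/CCOCc1ccc(OC)cc1 | intermediate
13 | (3S,5E)-1-[(tert-butyldimethylsilyl)oxy]-3-hydroxy-8-[(4-methoxybenzyl)oxy]-6-methyloct-5-en-2-one | CC(C)(C)[Si](C)(C)OCC(=O)[C@@H](O)C/C=C(C)/CCOCc1ccc(OC)cc1 | intermediate
14 | (triphenylphosphoranylidene)ketene (Bestmann ylide) | O=C=C=P(c1ccccc1)(c1ccccc1)c1ccccc1 | starting material
15 | (triphenylphosphoranylidene)acetate ester of the C3 hydroxyl of 13 | CC(C)(C)[Si](C)(C)OCC(=O)[C@H](C/C=C(C)/CCOCc1ccc(OC)cc1)OC(=O)C=P(c1ccccc1)(c1ccccc1)c1ccccc1 | intermediate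
16 | (5S)-4-{[(tert-butyldimethylsilyl)oxy]methyl}-5-{(2E)-5-[(4-methoxybenzyl)oxy]-3-methylpent-2-en-1-yl}furan-2(5H)-one | O=C1C=C(CO[Si](C)(C)C(C)(C)C)[C@H](C/C=C(C)/CCOCc2ccc(OC)cc2)O1 | intermediate
17 | (2Z,4S,6E)-3-{[(tert-butyldimethylsilyl)oxy]methyl}-4-hydroxy-N-methoxy-9-[(4-methoxybenzyl)oxy]-N,7-dimethylnona-2,6-dienamide | CON(C)C(=O)/C=C(/CO[Si](C)(C)C(C)(C)C)[C@@H](O)C/C=C(C)/CCOCc1ccc(OC)cc1 | intermediate
18 | (2Z,4S,6E)-4-[(tert-butyldimethylsilyl)oxy]-3-{[(tert-butyldimethylsilyl)oxy]methyl}-N-methoxy-9-[(4-methoxybenzyl)oxy]-N,7-dimethylnona-2,6-dienamide | CON(C)C(=O)/C=C(/CO[Si](C)(C)C(C)(C)C)[C@@H](O[Si](C)(C)C(C)(C)C)C/C=C(C)/CCOCc1ccc(OC)cc1 | intermediate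
19 | prop-2-yn-1-ol | C#CCO | starting material
20 | triethyl(prop-2-yn-1-yloxy)silane | C#CCO[Si](CC)(CC)CC | intermediate
21 | lithium acetylide of 20 | [Li]C#CCO[Si](CC)(CC)CC | intermediate
22 | (5Z,7S,9E)-7-[(tert-butyldimethylsilyl)oxy]-6-{[(tert-butyldimethylsilyl)oxy]methyl}-12-[(4-methoxybenzyl)oxy]-10-methyl-1-[(triethylsilyl)oxy]dodeca-5,9-dien-2-yn-4-one | CC[Si](CC)(CC)OCC#CC(=O)/C=C(/CO[Si](C)(C)C(C)(C)C)[C@@H](O[Si](C)(C)C(C)(C)C)C/C=C(C)/CCOCc1ccc(OC)cc1 | intermediate
23 | (4R,5Z,7S,9E)-7-[(tert-butyldimethylsilyl)oxy]-6-{[(tert-butyldimethylsilyl)oxy]methyl}-12-[(4-methoxybenzyl)oxy]-10-methyl-1-[(triethylsilyl)oxy]dodeca-5,9-dien-2-yn-4-ol | CC[Si](CC)(CC)OCC#C[C@H](O)/C=C(/CO[Si](C)(C)C(C)(C)C)[C@@H](O[Si](C)(C)C(C)(C)C)C/C=C(C)/CCOCc1ccc(OC)cc1 | intermediate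
24 | sodium 1,2-oxaluminol-3-ene alanate from 23 (O6–Al–C11=C7–C6 ring; two 2-methoxyethoxy ligands on Al) | COCCO[Al-]1(OCCOC)O[C@H](/C=C(/CO[Si](C)(C)C(C)(C)C)[C@@H](O[Si](C)(C)C(C)(C)C)C/C=C(C)/CCOCc2ccc(OC)cc2)C=C1CO[Si](CC)(CC)CC.[Na+] | intermediate
25 | (2Z,4R,5Z,7S,9E)-7-[(tert-butyldimethylsilyl)oxy]-6-{[(tert-butyldimethylsilyl)oxy]methyl}-2-iodo-12-[(4-methoxybenzyl)oxy]-10-methyl-1-[(triethylsilyl)oxy]dodeca-2,5,9-trien-4-ol | CC[Si](CC)(CC)OC/C(I)=C/[C@H](O)/C=C(/CO[Si](C)(C)C(C)(C)C)[C@@H](O[Si](C)(C)C(C)(C)C)C/C=C(C)/CCOCc1ccc(OC)cc1 | intermediate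
26 | triethylsilyl ether of 27 at the 3-(hydroxymethyl) group | CC[Si](CC)(CC)OCC1=C[C@@H](/C=C(/CO[Si](C)(C)C(C)(C)C)[C@@H](O[Si](C)(C)C(C)(C)C)C/C=C(C)/CCOCc2ccc(OC)cc2)OC1=O | intermediate
27 | (5R)-5-{(1Z,3S,5E)-3-[(tert-butyldimethylsilyl)oxy]-2-{[(tert-butyldimethylsilyl)oxy]methyl}-8-[(4-methoxybenzyl)oxy]-6-methylocta-1,5-dien-1-yl}-3-(hydroxymethyl)furan-2(5H)-one | OCC1=C[C@@H](/C=C(/CO[Si](C)(C)C(C)(C)C)[C@@H](O[Si](C)(C)C(C)(C)C)C/C=C(C)/CCOCc2ccc(OC)cc2)OC1=O | intermediate
28 | (5R)-5-{(1Z,3S)-3-[(tert-butyldimethylsilyl)oxy]-2-{[(tert-butyldimethylsilyl)oxy]methyl}-4-[(2R,3R)-3-{2-[(4-methoxybenzyl)oxy]ethyl}-3-methyloxiran-2-yl]but-1-en-1-yl}-3-(hydroxymethyl)furan-2(5H)-one | OCC1=C[C@@H](/C=C(/CO[Si](C)(C)C(C)(C)C)[C@@H](O[Si](C)(C)C(C)(C)C)C[C@H]2O[C@]2(C)CCOCc2ccc(OC)cc2)OC1=O | intermediate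
29 | 3-(bromomethyl) analogue of 28 | BrCC1=C[C@@H](/C=C(/CO[Si](C)(C)C(C)(C)C)[C@@H](O[Si](C)(C)C(C)(C)C)C[C@H]2O[C@]2(C)CCOCc2ccc(OC)cc2)OC1=O | intermediate
30 | (5R)-3-(bromomethyl)-5-{(1Z,3S)-3-[(tert-butyldimethylsilyl)oxy]-2-{[(tert-butyldimethylsilyl)oxy]methyl}-4-[(2R,3R)-3-(2-hydroxyethyl)-3-methyloxiran-2-yl]but-1-en-1-yl}furan-2(5H)-one | BrCC1=C[C@@H](/C=C(/CO[Si](C)(C)C(C)(C)C)[C@@H](O[Si](C)(C)C(C)(C)C)C[C@H]2O[C@]2(C)CCO)OC1=O | intermediate
31 | 2-[(2R,3R)-3-{(2S,3Z)-4-[(2R)-4-(bromomethyl)-5-oxo-2,5-dihydrofuran-2-yl]-2-[(tert-butyldimethylsilyl)oxy]-3-{[(tert-butyldimethylsilyl)oxy]methyl}but-3-en-1-yl}-2-methyloxiran-2-yl]acetaldehyde | BrCC1=C[C@@H](/C=C(/CO[Si](C)(C)C(C)(C)C)[C@@H](O[Si](C)(C)C(C)(C)C)C[C@H]2O[C@]2(C)CC=O)OC1=O | intermediate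
32 | allylchromium(III) dichloride from 31 (Cr on C13) | Cl[Cr](Cl)CC1=C[C@@H](/C=C(/CO[Si](C)(C)C(C)(C)C)[C@@H](O[Si](C)(C)C(C)(C)C)C[C@H]2O[C@]2(C)CC=O)OC1=O | intermediate
33 | (1R,3S,4Z,6R,7R,8S,10R)-3,15-bis[(tert-butyldimethylsilyl)oxy]-1,10-epoxy-8-hydroxygermacra-4,11(13)-dien-12,6-olide | C=C1C(=O)O[C@@H]2/C=C(/CO[Si](C)(C)C(C)(C)C)[C@@H](O[Si](C)(C)C(C)(C)C)C[C@H]3O[C@]3(C)C[C@H](O)[C@@H]12 | intermediate
34 | angelic acid [(2Z)-2-methylbut-2-enoic acid] | C/C=C(/C)C(=O)O | starting material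
35 | (1R,3S,4Z,6R,7R,8R,10R)-8-angeloyloxy-3,15-bis[(tert-butyldimethylsilyl)oxy]-1,10-epoxygermacra-4,11(13)-dien-12,6-olide | C=C1C(=O)O[C@@H]2/C=C(/CO[Si](C)(C)C(C)(C)C)[C@@H](O[Si](C)(C)C(C)(C)C)C[C@H]3O[C@]3(C)C[C@@H](OC(=O)/C(C)=C\C)[C@@H]12 | intermediate
36 | (1R,3S,4Z,6R,7R,8R,10R)-8-angeloyloxy-1,10-epoxy-3,15-dihydroxygermacra-4,11(13)-dien-12,6-olide (CNP0187917.1) | C=C1C(=O)O[C@@H]2/C=C(/CO)[C@@H](O)C[C@H]3O[C@]3(C)C[C@@H](OC(=O)/C(C)=C\C)[C@@H]12 | target

**Step count**

Total: 22 steps. Longest linear sequence: 20 steps (but-3-yn-1-ol 1 through steps 1–3, 5–10 and 12–22 to 36).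

**Steps most likely to fail and their fallbacks**

1. Step 20 (ring closure). Three processes may defeat it. Slow ten-membered ring closure may let the Cr(III) Lewis acid or traces of base open the epoxide of the β,γ-epoxy aldehyde by α-deprotonation. The allylchromium may be protonated or couple intermolecularly. The aldehyde may be delivered to the face of C7 that gives the cis-fused lactone. The fallback makes the nucleophile as a stable, neutral allylboronate and closes the ring thermally, without a reductant or metal salts. It sets out from bromide 29. Pd-catalysed borylation (B2pin2, Pd2(dba)3, DMSO, 50 °C) should give the pinacol allylboronate F1. DDQ (CH2Cl2/pH 7 buffer) should then give the primary alcohol F2, and buffered Dess–Martin oxidation the boronate aldehyde F3. Heating F3 in toluene (90 °C, 1 mM) should close the ring by intramolecular allylboration through the same chair transition state; after triethanolamine work-up the sequence comes back to the route at 33.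

2. Step 21 (Mitsunobu angeloylation). The alkoxyphosphonium ion at the hindered medium-ring carbinol may eliminate toward C9 or C7 instead of being displaced, inversion may be incomplete, or the phosphine may isomerise the angelate to the tiglate. The fallback inverts C8 by oxidation and reagent-controlled reduction and then acylates with retention. It sets out from 33. Buffered Dess–Martin oxidation should give the C8 ketone F4. Reduction with (S)-Me-CBS and catecholborane (toluene, −40 °C), with the C7 branch acting as the large group, should give the 8R alcohol F5. Acylation of F5 with the mixed anhydride of angelic acid 34 and 2,4,6-trichlorobenzoyl chloride (Et3N, toluene, 80 °C) comes back to the route at 35.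

3. Step 9 (Weinreb opening of the temporary butenolide). The (Z)-γ-hydroxy amide may close back to the butenolide before it is silylated, or the amide nitrogen may add in conjugate fashion. The fallback opens the lactone reductively and builds the C6 carbinol by asymmetric alkynylation instead of ynone reduction. It sets out from 16. DIBAL-H (2.5 equiv, CH2Cl2, −78 → 0 °C) should give the (Z)-ene-1,4-diol F6. Pivaloyl chloride (pyridine, −20 °C) should acylate only the primary hydroxyl to give the monopivalate F7, and TBSOTf/2,6-lutidine should give the silyl ether F8. DIBAL-H should remove the pivalate to give the allylic alcohol F9, and MnO2 should give the (Z)-enal F10. Zn–ProPhenol-catalysed addition of alkyne 20 to F10 (Me2Zn, toluene, 0 °C; ligand enantiomer matched to the 6R carbinol) comes back to the route at 23, so that 17, 18 and 22 are bypassed.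

**Further compounds**

F1 | step 20 | pinacol allylboronate: 29 with CH2Br replaced by CH2B(pin) | CC1(C)OB(CC2=C[C@@H](/C=C(/CO[Si](C)(C)C(C)(C)C)[C@@H](O[Si](C)(C)C(C)(C)C)C[C@H]3O[C@]3(C)CCOCc3ccc(OC)cc3)OC2=O)OC1(C)C
F2 | step 20 | primary alcohol from F1 after PMB removal | CC1(C)OB(CC2=C[C@@H](/C=C(/CO[Si](C)(C)C(C)(C)C)[C@@H](O[Si](C)(C)C(C)(C)C)C[C@H]3O[C@]3(C)CCO)OC2=O)OC1(C)C
F3 | step 20 | boronate aldehyde (C8 = CHO) | CC1(C)OB(CC2=C[C@@H](/C=C(/CO[Si](C)(C)C(C)(C)C)[C@@H](O[Si](C)(C)C(C)(C)C)C[C@H]3O[C@]3(C)CC=O)OC2=O)OC1(C)C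
F4 | step 21 | (1R,3S,4Z,6R,7S,10R)-3,15-bis[(tert-butyldimethylsilyl)oxy]-1,10-epoxy-8-oxogermacra-4,11(13)-dien-12,6-olide (7S by priority change only) | C=C1C(=O)O[C@@H]2/C=C(/CO[Si](C)(C)C(C)(C)C)[C@@H](O[Si](C)(C)C(C)(C)C)C[C@H]3O[C@]3(C)CC(=O)[C@@H]12
F5 | step 21 | (1R,3S,4Z,6R,7R,8R,10R)-3,15-bis[(tert-butyldimethylsilyl)oxy]-1,10-epoxy-8-hydroxygermacra-4,11(13)-dien-12,6-olide | C=C1C(=O)O[C@@H]2/C=C(/CO[Si](C)(C)C(C)(C)C)[C@@H](O[Si](C)(C)C(C)(C)C)C[C@H]3O[C@]3(C)C[C@@H](O)[C@@H]12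
F6 | step 9 | (2Z,4S,6E)-3-{[(tert-butyldimethylsilyl)oxy]methyl}-9-[(4-methoxybenzyl)oxy]-7-methylnona-2,6-diene-1,4-diol | OC/C=C(/CO[Si](C)(C)C(C)(C)C)[C@@H](O)C/C=C(C)/CCOCc1ccc(OC)cc1
F7 | step 9 | 1-O-pivalate of F6 | CC(C)(C)C(=O)OC/C=C(/CO[Si](C)(C)C(C)(C)C)[C@@H](O)C/C=C(C)/CCOCc1ccc(OC)cc1
F8 | step 9 | 4-O-TBS ether of F7 | CC(C)(C)C(=O)OC/C=C(/CO[Si](C)(C)C(C)(C)C)[C@@H](O[Si](C)(C)C(C)(C)C)C/C=C(C)/CCOCc1ccc(OC)cc1
F9 | step 9 | (2Z,4S,6E)-4-[(tert-butyldimethylsilyl)oxy]-3-{[(tert-butyldimethylsilyl)oxy]methyl}-9-[(4-methoxybenzyl)oxy]-7-methylnona-2,6-dien-1-ol | OC/C=C(/CO[Si](C)(C)C(C)(C)C)[C@@H](O[Si](C)(C)C(C)(C)C)C/C=C(C)/CCOCc1ccc(OC)cc1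
F10 | step 9 | (2Z,4S,6E)-4-[(tert-butyldimethylsilyl)oxy]-3-{[(tert-butyldimethylsilyl)oxy]methyl}-9-[(4-methoxybenzyl)oxy]-7-methylnona-2,6-dienal | O=C/C=C(/CO[Si](C)(C)C(C)(C)C)[C@@H](O[Si](C)(C)C(C)(C)C)C/C=C(C)/CCOCc1ccc(OC)cc1
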